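The retrosynthesis first removes the epoxide oxygen on C7–C8 and the two acetyl groups. It then cuts C12–C13 (vinylogous aldol), C4–C12 (carbonylation of a C3=C4 enol triflate) and C11=CH2 (methylenation). Next it cuts C6–C7 of the nine-membered ring, and last C4a–C5 and C11a–C11 (three-component coupling on a dihydropyranone).
In the forward direction ring A is made first, as a lactone, by ring-closing metathesis, and both arms are attached in one operation. The nine-membered ring is closed by hydroboration/B-alkyl Suzuki–Miyaura coupling. The C11 methylene, the enol ether with its side chain, the acetates and the epoxide follow.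
The enabling feature is that C6 is an unfunctionalised CH2 two atoms from ring-fusion carbon C4a, so it is the terminus of a vinyl group on ring A. C7 is the methyl-bearing sp2 carbon of the E-C7=C8 olefin hidden in the trans-epoxide. C6–C7 is therefore an sp3–sp2 ring bond that closes without touching a stereocentre and carries a pre-set E geometry into the strained ring.
The C4 silyloxy centre from (R)-but-3-ene-1,2-diol directs C4a, C4a directs C11a (anti, anti), and C4 is later erased. C12 comes from a chiral Lewis-base catalyst, and C1 from acylation of the equilibrating lactol trans to C11. C7 and C8 come from outer-face attack on the planar-chiral E-cyclononene.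

Key step: step 7

Remark: the numbering is C1 (acetal carbon), O2, C3=C4, C4a and C11a (ring fusion), C5–C11 (nine-membered ring, methyl on C7, methylene on C11), C12–C16 (side chain).
Assumption: the two C11 carbinol epimers formed in step 6 are carried together, because this centre is erased in step 10. The ketene acetal geometry of 26 has no bearing on step 17.

Step 1
Reactants: 1 hex-4-yn-1-ol
Product: 3 (E)-5-iodohex-4-en-1-ol, via alkenylzirconocene 2 (not isolated)
Conditions: Cp2Zr(H)Cl (2.5 equiv), THF, 25 to 45 °C; then I2, THF, 0 °C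
Reagents that add atoms: iodine, II
Why: Syn hydrozirconation of the 2-alkyne, equilibrated by excess hydride toward the less hindered methyl-bearing carbon, followed by iodinolysis with retention should give the E-2-iodoalkene that fixes the later C7=C8 geometry.

Step 2
Reactants: 3 (E)-5-iodohex-4-en-1-ol
Product: 4 (E)-5-iodohex-4-enal
Conditions: Dess–Martin periodinane, CH2Cl2, 0 to 25 °C
Reagents that add atoms: none
Why: Dess–Martin oxidation stops at the aldehyde and leaves the alkenyl iodide untouched.

Step 3
Reactants: 5 (R)-but-3-ene-1,2-diol; 6 acryloyl chloride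
Product: 7 (R)-2-hydroxybut-3-en-1-yl acrylate
Conditions: 2,4,6-collidine, CH2Cl2, −78 °C
Reagents that add atoms: none
Why: Esterification with an acid chloride at low temperature and with a hindered base acylates the primary hydroxyl ahead of the secondary allylic one, and the stereocentre is not involved.

Step 4
Reactants: 7 (R)-2-hydroxybut-3-en-1-yl acrylate
Product: 8 (R)-2-(triethylsilyloxy)but-3-en-1-yl acrylate
Conditions: Et3SiCl, imidazole, CH2Cl2, 0 °C
Reagents that add atoms: chlorotriethylsilane, CC[Si](Cl)(CC)CC
Why: Standard silyl ether formation, with a group bulky enough to steer step 6 and labile enough to leave selectively in step 12.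

Step 5
Reactants: 8 (R)-2-(triethylsilyloxy)but-3-en-1-yl acrylate
Product: 9 (R)-5-(triethylsilyloxy)-5,6-dihydro-2H-pyran-2-one
Conditions: second-generation Grubbs catalyst RuCl2(=CHPh)(PCy3)(H2IMes) (3 mol %), CH2Cl2, 40 °C
Reagents that add atoms: none
Why: Ring-closing metathesis of an acrylate with a terminal alkene is a standard entry to 5,6-dihydropyran-2-ones and is driven by loss of ethene.

Step 6
Reactants: 9 (R)-5-(triethylsilyloxy)-5,6-dihydro-2H-pyran-2-one; 10 vinylmagnesium bromide; 4 (E)-5-iodohex-4-enal
Product: 12 (3R,4S,5R)-3-[(E)-1-hydroxy-5-iodohex-4-en-1-yl]-5-(triethylsilyloxy)-4-vinyltetrahydro-2H-pyran-2-one, via magnesium enolate 11 (not isolated)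
Conditions: 10 (2.2 equiv), CuBr·SMe2 (1.1 equiv), THF/Me2S, −78 °C; add 9; then 4, −78 °C; aq. NH4Cl
Reagents that add atoms: none
Why: In this tandem conjugate addition–aldol (three-component coupling) the vinyl cuprate attacks C4a anti to the neighbouring C4 silyloxy group and the enolate then takes up aldehyde 4 at C11a anti to the new vinyl group, which sets the trans C4a/C11a pair, while the C11 carbinol centre is uncontrolled and is erased in step 10.

Step 7
Reactants: 12 (3R,4S,5R)-3-[(E)-1-hydroxy-5-iodohex-4-en-1-yl]-5-(triethylsilyloxy)-4-vinyltetrahydro-2H-pyran-2-one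
Product: 14 (4R,4aS,7E,11aR)-11-hydroxy-7-methyl-4-(triethylsilyloxy)-3,4,4a,5,6,9,10,11,11a-nonahydrocyclonona[c]pyran-1-one, via bis-boron adduct 13 (not isolated)
Conditions: 9-BBN (3 equiv), THF, 0 to 25 °C; then slow addition to Pd(dppf)Cl2 (15 mol %), AsPh3, Cs2CO3, DMF/THF/H2O, 45 °C, 1 mM
Reagents that add atoms: none
Why: 9-BBN adds anti-Markovnikov to the only monosubstituted alkene (C5=C6) and masks the C11 hydroxyl as a borinate, then zerovalent palladium inserts into the C7–I bond with retention, base-assisted transmetallation moves the primary C6 alkyl group from boron to divalent palladium, and reductive elimination forges C6–C7. The closest known reaction type is the intramolecular B-alkyl Suzuki–Miyaura coupling, which has been used to close E-configured trisubstituted cyclononenes and larger rings. The nine-membered carbocycle closes by reductive elimination from a ten-membered palladacycle, an endocyclic sp3–sp2 closure in which no ring atom has to rehybridise. No new stereocentre arises: the E geometry of C7=C8 is carried over from iodide 4, and the sense of planar chirality of the new ring is imposed by the trans C4a/C11a pair, which later directs the epoxidation. The step needs chemoselective hydroboration, secured by keeping C11 at the carbinol level so that no second 1-alkene is present and by the inertness of the trisubstituted iodoalkene and the lactone toward 9-BBN, and it needs cyclisation to beat oligomerisation, secured by the two arms sitting on adjacent carbons of ring A and by slow addition at high dilution. A two-electron transmetallation is preferred to a radical coupling because it cannot scramble the olefin geometry.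

Step 8
Reactants: 14 bicyclic lactone
Product: 15 bicyclic lactol (C1 is CH(OH) and is drawn with 1-OH trans to C11; otherwise as 14)
Conditions: iBu2AlH (2.3 equiv), CH2Cl2, −78 °C; aq. potassium sodium tartrate
Reagents that add atoms: none
Why: Partial reduction of a δ-lactone with iBu2AlH stops at the aluminium hemiacetal at low temperature (one equivalent is consumed by the free hydroxyl), and the lactol equilibrates at C1, so this centre is not yet fixed.

Step 9
Reactants: 15 bicyclic lactol
Product: 16 1-O-(tert-butyldiphenylsilyl) acetal of 15 (silyloxy group trans to C11; 11-OH free)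
Conditions: tBuPh2SiCl (1.1 equiv), imidazole, CH2Cl2, 0 °C
Reagents that add atoms: tert-butylchlorodiphenylsilane, CC(C)(C)[Si](Cl)(c1ccccc1)c1ccccc1
Why: In this silyl ether formation the more acidic and less hindered anomeric hydroxyl should react with the bulky chlorosilane before the ring carbinol at C11, and the equilibrating lactol is drained through the anomer whose oxygen lies trans to the C11a substituent.

Step 10
Reactants: 16 1-O-silyl acetal with free 11-OH
Product: 17 11-ketone of 16
Conditions: Dess–Martin periodinane, pyridine, CH2Cl2, 0 °C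
Reagents that add atoms: none
Why: Buffered Dess–Martin oxidation merges both C11 epimers into one ketone under neutral conditions that should spare the C11a centre and the β-acetal oxygen.

Step 11
Reactants: 17 11-ketone
Product: 18 11-methylene compound (C11=CH2; 4-OSiEt3; 1-OSiPh2tBu)
Conditions: Cp2TiMe2, toluene, 70 °C, dark
Reagents that add atoms: dimethyltitanocene, C[Ti](C)(C1C=CC=C1)C1C=CC=C1
Why: Petasis methylenation proceeds through a non-basic titanium methylidene, so enolisation, epimerisation at C11a and β-elimination of the acetal oxygen, which threaten a Wittig reaction here, should be avoided.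

Step 12
Reactants: 18 11-methylene compound
Product: 19 4-alcohol (4R; 1-OSiPh2tBu retained)
Conditions: PPTS (cat.), MeOH/CH2Cl2, 0 °C
Reagents that add atoms: none
Why: Mild acid-catalysed methanolysis cleaves a secondary triethylsilyl ether much faster than the bulky and electronically deactivated anomeric tert-butyldiphenylsilyl ether.

Step 13
Reactants: 19 4-alcohol
Product: 20 4-ketone
Conditions: Dess–Martin periodinane, pyridine, CH2Cl2, 0 °C
Reagents that add atoms: none
Why: Buffered Dess–Martin oxidation erases the auxiliary C4 centre without base, so the adjacent C4a centre should stay trans.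

Step 14
Reactants: 20 4-ketone
Product: 22 C3=C4 enol triflate, via potassium enolate 21 (not isolated)
Conditions: KN(SiMe3)2, THF, −78 °C; then N-(5-chloro-2-pyridyl)bis(trifluoromethanesulfonimide), −78 °C
Reagents that add atoms: Comins reagent, FC(F)(F)S(=O)(=O)N(c1ccc(Cl)cn1)S(=O)(=O)C(F)(F)F
Why: Kinetic deprotonation by a bulky amide should take place at the open C3 methylene and not at the tertiary C4a–H that is shielded by the nine-membered ring, and O-triflation of this enolate (enol triflate synthesis) installs the C3=C4 enol ether of ring A.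

Step 15
Reactants: 22 enol triflate
Product: 23 4-carbaldehyde (C12 aldehyde on the C3=C4 enol ether)
Conditions: Pd(PPh3)4 (10 mol %), LiCl, CO (1 atm), Bu3SnH (slow addition), THF, 50 °C
Reagents that add atoms: carbon monoxide, [C-]#[O+]
Why: Palladium-catalysed reductive carbonylation (formylation) of an alkenyl triflate runs by oxidative addition, CO insertion and hydride transfer from tin, and slow addition of the hydride keeps direct reduction down.

Step 16
Reactants: 24 methyl tiglate
Product: 26 tert-butyl[(1-methoxy-2-methylbuta-1,3-dien-1-yl)oxy]dimethylsilane, via lithium dienolate 25 (not isolated)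
Conditions: LiN(iPr)2, THF/DMPU, −78 °C; then tBuMe2SiCl
Reagents that add atoms: tert-butylchlorodimethylsilane, CC(C)(C)[Si](C)(C)Cl
Why: γ-Deprotonation of the unsaturated ester and O-silylation of the dienolate is the standard route to silyl dienol ethers.

Step 17
Reactants: 23 4-carbaldehyde; 26 silyl dienol ether
Product: 27 (12S)-alcohol with the complete methyl (E)-2-methylpent-2-enoate side chain (1-OSiPh2tBu retained)
Conditions: SiCl4, (S,S)-BINAM-derived bisphosphoramide (5 mol %), iPr2NEt (cat.), CH2Cl2, −78 °C; aq. NaHCO3/KF
Reagents that add atoms: none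
Why: In this catalytic enantioselective vinylogous Mukaiyama aldol reaction the chiral Lewis-base-bound silyl cation activates the aldehyde, and the dienol ether attacks through its γ-carbon on the Si face exposed by the chosen catalyst antipode, which sets 12S under reagent control and delivers the E-enoate.

Step 18
Reactants: 27 (12S)-alcohol
Product: 28 1,12-diol (C1 lactol drawn with 1-OH trans to C11)
Conditions: Bu4NF, AcOH, THF, 0 °C
Reagents that add atoms: none
Why: Buffered fluoride cleaves the anomeric silyl ether quickly because the lactolate is a good leaving group on silicon, and the buffer protects the ester and the enol ether.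

Step 19
Reactants: 28 1,12-diol
Product: 29 7,8-deoxy precursor (1,12-diacetate with the E-C7=C8 olefin)
Conditions: Ac2O, Et3N, DMAP (cat.), CH2Cl2, 0 °C
Reagents that add atoms: acetic anhydride, CC(=O)OC(C)=O
Why: DMAP-catalysed acetylation esterifies both hydroxyls at once with retention at C12, and the equilibrating lactol should be acylated as the anomer whose oxygen lies trans to the C11a substituent, which fixes 1R.

Step 20
Reactants: 29 7,8-deoxy precursor
Product: 30 target CNP0184381.1
Conditions: dimethyldioxirane (1.0 equiv), acetone/CH2Cl2, −78 to −40 °C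
Reagents that add atoms: dimethyldioxirane, CC1(C)OO1
Why: Electrophilic epoxidation should pick the strained, most electron-rich E-C7=C8 bond over the C11 methylene, the acyloxy-deactivated enol ether and the enoate, and can reach it only from the outer face of the conformer imposed by the trans ring fusion (the same relative topology as in the related trans-fused E-cyclononene/exo-methylene sesquiterpene skeleton), so that syn addition sets the 7S,8S trans-epoxide.

Compound list
1 | hex-4-yn-1-ol | CC#CCCCO | starting material
2 | (E)-alkenylzirconocene chloride derived from 1, O-zirconated | C/C(=C\CCCO[Zr](Cl)(C1C=CC=C1)C1C=CC=C1)[Zr](Cl)(C1C=CC=C1)C1C=CC=C1 | intermediate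
3 | (E)-5-iodohex-4-en-1-ol | C/C(I)=C\CCCO | intermediate
4 | (E)-5-iodohex-4-enal | C/C(I)=C\CCC=O | intermediate
5 | (R)-but-3-ene-1,2-diol | C=C[C@@H](O)CO | starting material
6 | acryloyl chloride | C=CC(=O)Cl | starting material
7 | (R)-2-hydroxybut-3-en-1-yl acrylate | C=C[C@@H](O)COC(=O)C=C | intermediate
8 | (R)-2-(triethylsilyloxy)but-3-en-1-yl acrylate | C=C[C@@H](O[Si](CC)(CC)CC)COC(=O)C=C | intermediate
9 | (R)-5-(triethylsilyloxy)-5,6-dihydro-2H-pyran-2-one | O=C1C=C[C@@H](O[Si](CC)(CC)CC)CO1 | intermediate
10 | vinylmagnesium bromide | C=C[Mg]Br | starting material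
11 | bromomagnesium enolate of (5R)-trans-5-(triethylsilyloxy)-4-vinyltetrahydropyran-2-one | C=C[C@@H]1[C@@H](O[Si](CC)(CC)CC)COC(O[Mg]Br)=C1 | intermediate
12 | (3R,4S,5R)-3-[(E)-1-hydroxy-5-iodohex-4-en-1-yl]-5-(triethylsilyloxy)-4-vinyltetrahydro-2H-pyran-2-one (C11 epimers) | C=C[C@@H]1[C@@H](O[Si](CC)(CC)CC)COC(=O)[C@H]1C(O)CC/C=C(\C)I | intermediate
13 | bis-boron adduct of 12 (C6 B-alkyl-9-BBN, C11 O-borinate) | C1CCC2CCCC1B2CC[C@@H]1[C@@H](O[Si](CC)(CC)CC)COC(=O)[C@H]1C(OB1C2CCCC1CCC2)CC/C=C(\C)I | intermediate
14 | (4R,4aS,7E,11aR)-11-hydroxy-7-methyl-4-(triethylsilyloxy)-3,4,4a,5,6,9,10,11,11a-nonahydrocyclonona[c]pyran-1-one (C11 epimers) | OC1CC/C=C(\C)CC[C@@H]2[C@@H](O[Si](CC)(CC)CC)COC(=O)[C@@H]12 | intermediate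
15 | lactol of 14 (1-OH drawn trans to C11, anomers equilibrate) | OC1CC/C=C(\C)CC[C@@H]2[C@@H](O[Si](CC)(CC)CC)CO[C@H](O)[C@@H]12 | intermediate
16 | 1-O-(tert-butyldiphenylsilyl) acetal of 15, 11-OH free | OC1CC/C=C(\C)CC[C@@H]2[C@@H](O[Si](CC)(CC)CC)CO[C@H](O[Si](c3ccccc3)(c3ccccc3)C(C)(C)C)[C@@H]12 | intermediate
17 | 11-ketone of 16 | O=C1CC/C=C(\C)CC[C@@H]2[C@@H](O[Si](CC)(CC)CC)CO[C@H](O[Si](c3ccccc3)(c3ccccc3)C(C)(C)C)[C@@H]12 | intermediate
18 | 11-methylene compound | C=C1CC/C=C(\C)CC[C@@H]2[C@@H](O[Si](CC)(CC)CC)CO[C@H](O[Si](c3ccccc3)(c3ccccc3)C(C)(C)C)[C@@H]12 | intermediate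
19 | 4-alcohol | C=C1CC/C=C(\C)CC[C@@H]2[C@@H](O)CO[C@H](O[Si](c3ccccc3)(c3ccccc3)C(C)(C)C)[C@@H]12 | intermediate
20 | 4-ketone | C=C1CC/C=C(\C)CC[C@@H]2C(=O)CO[C@H](O[Si](c3ccccc3)(c3ccccc3)C(C)(C)C)[C@@H]12 | intermediate
21 | potassium C3=C4 enolate of 20 | C=C1CC/C=C(\C)CC[C@@H]2C([O-])=CO[C@H](O[Si](c3ccccc3)(c3ccccc3)C(C)(C)C)[C@@H]12.[K+] | intermediate
22 | C3=C4 enol triflate | C=C1CC/C=C(\C)CC[C@@H]2C(OS(=O)(=O)C(F)(F)F)=CO[C@H](O[Si](c3ccccc3)(c3ccccc3)C(C)(C)C)[C@@H]12 | intermediate
23 | 4-carbaldehyde (C12 aldehyde) | C=C1CC/C=C(\C)CC[C@@H]2C(C=O)=CO[C@H](O[Si](c3ccccc3)(c3ccccc3)C(C)(C)C)[C@@H]12 | intermediate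
24 | methyl tiglate, methyl (E)-2-methylbut-2-enoate | C/C=C(\C)C(=O)OC | starting material
25 | lithium dienolate of 24 | C=CC(C)=C(OC)[O-].[Li+] | intermediate
26 | tert-butyl[(1-methoxy-2-methylbuta-1,3-dien-1-yl)oxy]dimethylsilane | C=CC(C)=C(OC)O[Si](C)(C)C(C)(C)C | intermediate
27 | (12S)-alcohol with the complete side chain, 1-O-silyl acetal | C=C1CC/C=C(\C)CC[C@@H]2C([C@H](C/C=C(\C)C(=O)OC)O)=CO[C@H](O[Si](c3ccccc3)(c3ccccc3)C(C)(C)C)[C@@H]12 | intermediate
28 | 1,12-diol (C1 lactol) | C=C1CC/C=C(\C)CC[C@@H]2C([C@H](C/C=C(\C)C(=O)OC)O)=CO[C@H](O)[C@@H]12 | intermediate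
29 | 7,8-deoxy precursor, 1,12-diacetate | C=C1CC/C=C(\C)CC[C@@H]2C([C@H](C/C=C(\C)C(=O)OC)OC(C)=O)=CO[C@H](OC(C)=O)[C@@H]12 | intermediate
30 | CNP0184381.1 (1R,4aS,7S,8S,11aR,12S) | C=C1CC[C@@H]2O[C@@]2(C)CC[C@@H]2C([C@H](C/C=C(\C)C(=O)OC)OC(C)=O)=CO[C@H](OC(C)=O)[C@@H]12 | target

Total step count: 20. The longest linear sequence is 17 steps (steps 3–15 and 17–20). Steps 1–2 and step 16 are convergent side branches.

Steps most likely to fail

Step 7. Closure of the strained ring may lose out to oligomerisation, protodeboronation or β-hydride elimination at the alkylpalladium stage. The fallback sets out from 12 and comes back at 14. Borane 13 is oxidised instead (NaBO3·4H2O) to the diol lactone F1. Its primary hydroxyl is exchanged selectively for iodide (I2, PPh3, imidazole) to give the diiodide F2. The same C6–C7 bond is then closed by a nickel-catalysed reductive cross-electrophile coupling of the alkyl iodide with the alkenyl iodide (NiBr2(dme), 4,4'-di-tert-butyl-2,2'-bipyridine, Zn, DMA, high dilution). This coupling needs neither boron nor base, and at this stage no alkene lies within reach of the transient C6 radical.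

Step 14. Deprotonation may occur at C4a, which leads to the tetrasubstituted enol triflate or to epimerisation of the ring fusion. The fallback sets out from 20 and comes back at 23. The ketone is condensed with hydrazine (N2H4·H2O, Et3N, EtOH) to the hydrazone F3. A Barton vinyl iodide synthesis (I2, tetramethylguanidine, THF, 0 °C) then eliminates toward the less substituted C3 side to give the C3=C4 alkenyl iodide F4. F4 enters the same palladium-catalysed reductive carbonylation as 22.

Step 17. The Lewis acid may ionise the new C12–O bond next to the enol ether, and facial selectivity on a hindered, electron-rich aldehyde may be poor. The fallback sets out from 22 and 26 and comes back at 27, and it reverses the polarity of the C4–C12 union. Dienol ether 26 is alkylated at its γ-carbon with trimethyl orthoformate (ZnBr2 cat.) to the acetal ester F5. Mild hydrolysis (wet silica, oxalic acid) gives the aldehyde ester F6. Enol triflate 22 is then added to F6 in a Nozaki–Hiyama–Kishi reaction (CrCl2, NiCl2 cat., chiral oxazoline–sulfonamide ligand, MeCN) under neutral conditions, with the ligand controlling C12.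

Further compounds
F1 | step 7 | (3R,4S,5R)-3-[(E)-1-hydroxy-5-iodohex-4-en-1-yl]-4-(2-hydroxyethyl)-5-(triethylsilyloxy)tetrahydro-2H-pyran-2-one | OCC[C@@H]1[C@@H](O[Si](CC)(CC)CC)COC(=O)[C@H]1C(O)CC/C=C(\C)I
F2 | step 7 | (3R,4S,5R)-3-[(E)-1-hydroxy-5-iodohex-4-en-1-yl]-4-(2-iodoethyl)-5-(triethylsilyloxy)tetrahydro-2H-pyran-2-one | ICC[C@@H]1[C@@H](O[Si](CC)(CC)CC)COC(=O)[C@H]1C(O)CC/C=C(\C)I
F3 | step 14 | hydrazone of ketone 20 | C=C1CC/C=C(\C)CC[C@@H]2C(=NN)CO[C@H](O[Si](c3ccccc3)(c3ccccc3)C(C)(C)C)[C@@H]12
F4 | step 14 | C3=C4 alkenyl iodide (4-iodo analogue of 22) | C=C1CC/C=C(\C)CC[C@@H]2C(I)=CO[C@H](O[Si](c3ccccc3)(c3ccccc3)C(C)(C)C)[C@@H]12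
F5 | step 17 | methyl (E)-5,5-dimethoxy-2-methylpent-2-enoate | COC(OC)C/C=C(\C)C(=O)OC
F6 | step 17 | methyl (E)-2-methyl-5-oxopent-2-enoate | O=CC/C=C(\C)C(=O)OC
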